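**Retrosynthetic overview**
1. Mitorubrinic acid ⇒ global deprotection (tBu ester and two aryl TBS ethers) of azaphilone **19**.
2. The pyran ring (O2–C3 bond) ⇐ 6-endo oxa-cyclisation of the C1 hydroxymethylene enol onto the enynone alkyne of dearomatised ortho-quinol ester **18**.
3. Key step: the C7 quaternary acyloxy stereocentre ⇐ enantioselective dearomative ortho-acyloxylation at C-2 of the 2-methylresorcinol **12**. The catalyst is a chiral aryl iodide (**17**), and a protected orsellinyl peracid (**11**) is both terminal oxidant and acyl donor.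
4. **12** ⇐ Sonogashira coupling of bromo-aldehyde **4** with enynoate **8**. **4** comes from 2,6-dimethoxytoluene by Rieche formylation, Comins ortho-bromination and BBr3 demethylation.
5. Ring order: the benzene ring is pre-formed, then dearomatised (C7 set), then the pyran ring closes.

**Assumptions.**
- The (S,S)-lactamide iodoarene **17** is assumed to give the (7R) sense. The enantiomeric catalyst, made from (S)-lactate, is used if screening shows otherwise.
- The enynoate is made in two steps because I assume it is not purchasable.
- The catalyst is made in two steps from commercial methyl (R)-lactate and 2-iodoresorcinol.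

---

**Step 1**
Reactants: 1 (2,6-dimethoxytoluene)
Product: 2 (2,4-dimethoxy-3-methylbenzaldehyde)
Conditions: Cl2CHOMe, TiCl4, CH2Cl2, 0 °C; then H2O
Reagents that add atoms: dichloromethyl methyl ether, COC(Cl)Cl (gives the CHO carbon); water, O (gives the CHO oxygen on work-up)
Why: Rieche formylation goes to C-3, which is ortho to one OMe and para to the other, so it is the most activated position.

**Step 2**
Reactants: 2
Product: 3 (6-bromo-2,4-dimethoxy-3-methylbenzaldehyde)
Conditions: LiN(Me)CH2CH2NMe2 (from N,N,N′-trimethylethylenediamine and n-BuLi), THF, 0 °C; n-BuLi, –20 °C; BrCCl2CCl2Br, –78 °C to rt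
Reagents that add atoms: 1,2-dibromotetrachloroethane, BrC(Cl)(Cl)C(Cl)(Cl)Br
Why: Comins in-situ α-amino-alkoxide protection directs lithiation to the only free position ortho to the masked aldehyde (C-6), and the aryllithium is trapped as the bromide.

**Step 3**
Reactants: 3
Product: 4 (6-bromo-2,4-dihydroxy-3-methylbenzaldehyde)
Conditions: BBr3 (4 equiv), CH2Cl2, –78 to 0 °C; H2O quench
Reagents that add atoms: none
Why: BBr3 cleaves both aryl methyl ethers (Lewis-acid ether cleavage), and the aryl bromide and the H-bonded, deactivated aldehyde survive.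

**Step 4**
Reactants: 5 (3-(trimethylsilyl)propiolaldehyde); 6 (tert-butyl diethylphosphonoacetate)
Product: 7 (tert-butyl (E)-5-(trimethylsilyl)pent-2-en-4-ynoate)
Conditions: LiCl, iPr2NEt, MeCN, 0 °C to rt
Reagents that add atoms: none
Why: Masamune–Roush Horner–Wadsworth–Emmons olefination gives the (E)-enoate.

**Step 5**
Reactants: 7
Product: 8 (tert-butyl (E)-pent-2-en-4-ynoate)
Conditions: K2CO3 (0.1 equiv), MeOH, 0 °C, 10 min; cold work-up, product used as a solution (volatile)
Reagents that add atoms: none
Why: Mild protodesilylation of the alkynyl-TMS group leaves the hindered tBu enoate intact.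

**Step 6**
Reactants: 9 (orsellinic acid, 2,4-dihydroxy-6-methylbenzoic acid)
Product: 10 (2,4-bis(tert-butyldimethylsilyloxy)-6-methylbenzoic acid)
Conditions: TBSCl (3.5 equiv), imidazole, DMF, 23 °C; then THF/H2O, aq. citric acid, 0 °C
Reagents that add atoms: TBSCl, CC(C)(C)[Si](C)(C)Cl
Why: Both phenols are silylated, and the labile silyl ester is hydrolysed on acidic work-up, leaving the free acid.

**Step 7**
Reactants: 10
Product: 11 (2,4-bis(TBSO)-6-methylperbenzoic acid)
Conditions: Ghosez reagent, CH2Cl2, 0 °C; then urea·H2O2, pyridine, 0 °C (generated in solution and used immediately)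
Reagents that add atoms: hydrogen peroxide (as urea·H2O2), OO
Why: The acid chloride is made under neutral conditions, so the TBS ethers survive, and perhydrolysis gives the peracid.

**Step 8**
Reactants: 4; 8
Product: 12 (tert-butyl (E)-5-(2-formyl-3,5-dihydroxy-4-methylphenyl)pent-2-en-4-ynoate)
Conditions: Pd(PPh3)2Cl2 (5 mol%), CuI (10 mol%), Et3N, DMF, 35 °C
Reagents that add atoms: none
Why: Sonogashira coupling of the aryl bromide with the terminal enyne. The free phenols and the aldehyde are tolerated because neither phenol is ortho to the new alkyne.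

**Step 9**
Reactants: 13 (methyl (R)-lactate, 2.4 equiv); 14 (2-iodoresorcinol)
Product: 15 (dimethyl (S,S)-2,2′-[(2-iodo-1,3-phenylene)bis(oxy)]dipropanoate)
Conditions: PPh3 (2.5 equiv), DIAD (2.5 equiv), THF, 0 °C to rt, 12 h
Reagents that add atoms: none
Why: Double Mitsunobu etherification inverts each lactate carbon, so the (R)-lactate gives the (S)-aryloxy ester at both centres.

**Step 10**
Reactants: 15; 16 (2,4,6-trimethylaniline)
Product: 17 ((S,S)-2-iodoresorcinol bis(N-mesityl-lactamide), the chiral iodoarene catalyst)
Conditions: Me3Al (5 equiv) pre-mixed with 16 (5 equiv), toluene, then 15, 80 °C, 16 h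
Reagents that add atoms: none (the mesityl amine is reactant 16)
Why: Me3Al-mediated aminolysis (Weinreb-type amidation) converts both methyl esters to anilides under non-basic conditions, so the α-aryloxy stereocentres are not racemised.

**Step 11 (key step)**
Reactants: 12; 11 (1.3 equiv); 17 (10 mol%)
Product: 18 (ortho-quinol orsellinate: (7R)-7-acyloxy-7-methyl-6,8-dione carrying the 2-hydroxymethylene group and the enynoate, tBu/TBS-protected)
Conditions: 17 (10 mol%), 11, CH2Cl2, –20 °C, 24 h, dark
Reagents that add atoms: none (the acyloxy group comes from reactant 11)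
Why: Proposed new method: the peracid oxidises ArI to a chiral hydroxy(acyloxy)-λ3-iodane. Ligand exchange with the resorcinol gives an aryloxy-iodane, whose phenoxenium-like C-2 (C-7 of the target) is attacked by the orsellinate carboxylate on one enantiotopic face, controlled by the lactamide N–H/C=O arms. The nearest known chemistry is Wessely acetoxylation of phenols (Pb(OAc)4/AcOH) and chiral-iodoarene-catalysed dearomative spirolactonisation and hydroxylation of naphthols. What is new is an intermolecular enantioselective ortho-acyloxylation of a 2-alkylresorcinol, with the peracid acting as both oxidant and acyl donor (net: 12 + ArCO3H → 18 + H2O). This sets the only stereocentre, C7 (R), and the non-enolisable quaternary centre cannot racemise.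

**Step 12**
Reactants: 18
Product: 19 (protected mitorubrinic acid: (7R) azaphilone with tBu acrylate and bis-TBS orsellinate)
Conditions: AgOTf (10 mol%), 2,6-di-tert-butyl-4-methylpyridine (20 mol%), CH2Cl2, 23 °C, 2 h, dark
Reagents that add atoms: none
Why: Ag(I)-catalysed 6-endo-dig hydroalkoxylation of the C1 enol onto the alkyne, a cycloisomerisation of the o-alkynyl-aldehyde enol type used for azaphilone pyran formation. C-3 is the δ-terminus of the dienone acceptor, which directs O to C-3 and forms the pyran ring. The stereocentre is untouched.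

**Step 13**
Reactants: 19
Product: 20 (mitorubrinic acid)
Conditions: TFA/CH2Cl2 (1:4), 0 °C, 1 h; evaporate; then Et3N·3HF, THF, 23 °C, 4 h (one pot, dark)
Reagents that add atoms: none (only H is added)
Why: TFA cleaves the tBu ester by E1 loss of isobutylene, and buffered HF removes the aryl silyl ethers, so the azaphilone, the ester and the (E)-acrylate survive.

---

**Compound list**
1 | 2,6-dimethoxytoluene | COc1cccc(OC)c1C | starting material
2 | 2,4-dimethoxy-3-methylbenzaldehyde | COc1ccc(C=O)c(OC)c1C | intermediate
3 | 6-bromo-2,4-dimethoxy-3-methylbenzaldehyde | COc1cc(Br)c(C=O)c(OC)c1C | intermediate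
4 | 6-bromo-2,4-dihydroxy-3-methylbenzaldehyde | Cc1c(O)cc(Br)c(C=O)c1O | intermediate
5 | 3-(trimethylsilyl)propiolaldehyde | C[Si](C)(C)C#CC=O | starting material
6 | tert-butyl diethylphosphonoacetate | CCOP(=O)(OCC)CC(=O)OC(C)(C)C | starting material
7 | tert-butyl (E)-5-TMS-pent-2-en-4-ynoate | C[Si](C)(C)C#C/C=C/C(=O)OC(C)(C)C | intermediate
8 | tert-butyl (E)-pent-2-en-4-ynoate | C#C/C=C/C(=O)OC(C)(C)C | intermediate
9 | orsellinic acid | Cc1cc(O)cc(O)c1C(=O)O | starting material
10 | 2,4-bis(TBSO)-6-methylbenzoic acid | Cc1cc(O[Si](C)(C)C(C)(C)C)cc(O[Si](C)(C)C(C)(C)C)c1C(=O)O | intermediate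
11 | 2,4-bis(TBSO)-6-methylperbenzoic acid | Cc1cc(O[Si](C)(C)C(C)(C)C)cc(O[Si](C)(C)C(C)(C)C)c1C(=O)OO | intermediate
12 | tert-butyl (E)-5-(2-formyl-3,5-dihydroxy-4-methylphenyl)pent-2-en-4-ynoate | Cc1c(O)cc(C#C/C=C/C(=O)OC(C)(C)C)c(C=O)c1O | intermediate
13 | methyl (R)-lactate | C[C@@H](O)C(=O)OC | starting material
14 | 2-iodoresorcinol | Oc1cccc(O)c1I | starting material
15 | dimethyl (S,S)-2,2′-[(2-iodo-1,3-phenylene)bis(oxy)]dipropanoate | C[C@H](Oc1cccc(O[C@@H](C)C(=O)OC)c1I)C(=O)OC | intermediate
16 | 2,4,6-trimethylaniline | Cc1cc(C)c(N)c(C)c1 | starting material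
17 | (S,S)-2-iodoresorcinol bis(N-mesityl-lactamide), chiral iodoarene catalyst | C[C@H](Oc1cccc(O[C@@H](C)C(=O)Nc2c(C)cc(C)cc2C)c1I)C(=O)Nc1c(C)cc(C)cc1C | intermediate
18 | dearomatised (7R) ortho-quinol orsellinate (hydroxymethylene enol) | O=C1C=C(C#C/C=C/C(=O)OC(C)(C)C)C(=CO)C(=O)[C@]1(C)OC(=O)c1c(C)cc(O[Si](C)(C)C(C)(C)C)cc1O[Si](C)(C)C(C)(C)C | intermediate
19 | protected mitorubrinic acid | Cc1cc(O[Si](C)(C)C(C)(C)C)cc(O[Si](C)(C)C(C)(C)C)c1C(=O)O[C@]1(C)C(=O)C=C2C=C(/C=C/C(=O)OC(C)(C)C)OC=C2C1=O | intermediate
20 | mitorubrinic acid | Cc1cc(O)cc(O)c1C(=O)O[C@]1(C)C(=O)C=C2C=C(/C=C/C(=O)O)OC=C2C1=O | target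

**Totals:** 13 steps in all. The longest linear sequence is 7 steps (1 → 2 → 3 → 4 → 12 → 18 → 19 → 20, i.e. steps 1, 2, 3, 8, 11, 12, 13).

**Three steps most likely to fail**
1. **Step 11, the proposed new dearomative acyloxylation.** The risks are low ee for an intermolecular nucleophile, para (C-5) attack, hydroxylation by the water formed, and Dakin or Baeyer–Villiger oxidation of the aldehyde by the peracid. Fallback (known chemistry): Cu(II)/(–)-sparteine/O2 hydroxylative dearomatisation of **12**, then Ag-cyclisation to the 7-hydroxy azaphilone. Next, DMAP-promoted acylation of the tertiary alcohol with the acid chloride of **10**, then the step 13 deprotection.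
2. **Step 12, pyran closure.** The electron-poor enoate could divert cyclisation to the 5-exo isobenzofuran. Fallback: couple the alkyne partner (E)-HC≡C–CH=CH–CH2OTBS in step 8, since it is not conjugated to an acceptor. Cyclise as in step 12, then install the acid by desilylation, MnO2 oxidation and Pinnick oxidation.
3. **Step 2, Comins ortho-bromination.** Lithiation could occur at C-5, ortho to the 4-OMe, instead of C-6. Fallback: drop the bromide route and use a Pd(II)/transient amino-acid directing-group, aldehyde-directed ortho C–H iodination of commercial 2,4-dihydroxy-3-methylbenzaldehyde to give the C-6 halide.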